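## Analysis of the target

Licoisoflavone A (16) is an isoflavone: a 4H-chromen-4-one (rings A and C) that carries ring B on C3. Ring A has hydroxyls at C5 and C7; ring B has hydroxyls at C2' and C4' and a prenyl group on C3' between them, so ring B is 1,2,3,4-tetrasubstituted. There is no stereocentre, so the task is one of connectivity, regiochemistry and functional-group tolerance. The sensitive unit is the prenyl alkene with a phenol on either side: acid adds a neighbouring hydroxyl across it to give a dimethylchroman, and electrophilic oxidants, hydrogenation and hot Lewis acids also consume it; ring A is in addition a C-nucleophilic phloroglucinol, and the pyranone is opened at C2 by hard nucleophiles. Three things make the synthesis hard: the C3–C1' bond to a crowded ring B, the placing of the prenyl group on C3' and not on C5' or on oxygen, and the release of four phenols at the end without acid, hydrogen or oxidant. The strategy rests on the carbon pattern around C3, which is bonded to C1' of ring B, to C2 and to C4. A chalcone holds the same atoms in a row, C4–Cα–Cβ–C1'; if C4 moves from Cα to Cβ, Cβ becomes C3 and Cα is left as C2 at the aldehyde oxidation level. Both rings can therefore be made with their substituents in place and joined by an aldol condensation, and the C3–C1' bond never has to be formed by a coupling.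

## Retrosynthetic reasoning

**16 from 15.** The last disconnection cuts the four O–allyl bonds of 15. Allyl ethers are chosen because palladium-catalysed allyl transfer to an amine removes them under neutral conditions. The prenyl group is a C-allyl unit without a leaving group and is not touched, and no acid is present when the phenols beside it become free. The forward step has to remove four groups, including the one on the hydrogen-bonded O5, without allylating C6 or C8.

**15 from 12.** Ring C is opened at the O1–C2 bond, which leads back through hemiacetal 14 and phenol 13 to the keto aldehyde 12. In 12 the future O1 is the only oxygen masked as an acid-labile methoxymethyl ether. Cutting here, and not at C4–C4a or C3–C1', exposes a 1,3-dicarbonyl chain that already holds every carbon of the target. The single acetal can be removed by mild acid while both phenols beside the prenyl group are still allyl ethers, so chroman formation has no hydroxyl to work with. Ring closure must also precede deallylation, because the doubly activated C–H of 12 would itself be allylated by a π-allyl palladium species.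

**12 from 11 (key).** In 12 the bond between the ketone carbon (C4) and the carbon bearing ring B (C3) is cut and C4 is reattached to the aldehyde carbon. This is the reverse of a 1,2-acyl shift and gives the linear chain of the trans-epoxy ketone 11. The cut is made here because the forward reaction then starts from a cation at the position the substrate stabilises best, the benzylic carbon ortho and para to two alkoxy groups, and ends in an aldehyde, the oxidation level C2 needs. The gain is that the C3–C1' bond already exists in 11 and that only a Lewis acid is needed. The oxidative aryl shift of a chalcone would call for electrophilic oxidants that attack the five isolated alkenes. The forward step must make the aroyl group migrate faster than hydride, and faster than any oxygen lone pair captures the cation.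

**11 from 10.** The two C–O bonds of the oxirane are cut to give the E-chalcone 10. A nucleophilic epoxidation of the Weitz–Scheffer type is required. It attacks only the electron-poor enone, gives the trans-epoxide, and leaves the prenyl and allyl alkenes alone, which a peracid would not. The masked 2'-oxygen prevents the cyclisations that free 2'-hydroxychalcones undergo under these conditions.

**10 from 8 and 5.** Cleaving the Cα=Cβ bond of 10 (through the aldol adduct 9) divides the molecule into the acetophenone 8 for ring A and the benzaldehyde 5 for ring B, two pieces of similar size. The condensation is base-mediated, so the allyl ethers, the acetal and the prenyl group pass through, and only 8 can enolise.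

**8 from 7 and 6.** In 8 the acetal O–C bond and then two allyl O–C bonds are cut, leading to 7 and then to the acetophenone 6 and allyl bromide 4. The order is set by the substrate: the para and one ortho hydroxyl of 6 are alkylated first. The remaining ortho hydroxyl, held in a hydrogen bond to the carbonyl, is left for the acetal, and it is the oxygen that has to become O1.

**5 from 3, 1 and 2.** In 5 the two allyl O–C bonds are cut (back to 3 and 4), and then the C3–prenyl bond, which leads to 2,4-dihydroxybenzaldehyde 1 and prenyl bromide 2. Putting the prenyl group on first, on the cheapest compound of the route, places the one step with imperfect regiochemistry at the start. Both phenols can then be capped as allyl ethers before any acid is used.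

## Alternatives that were turned down

Alternative 1: Ring B itself is disconnected. Four of its bonds (C1'–C2', C2'–C3', C4'–C5', C5'–C6') are cut, which leads to the chromon-3-yl enone diazoketone A1 and the prenyl-substituted siloxyalkyne A2.
- Forward key step: light triggers a Wolff rearrangement of A1 to a vinylketene. This adds A2 in a [2+2] sense, the cyclobutenone opens to a dienylketene, and 6π electrocyclisation with tautomerisation gives the phenol A3.
- For: the four substituents of ring B arrive in fixed positions, with the prenyl group between the two oxygens by construction and the two oxygens already differentiated. On regiocontrol this plan is stronger than the chosen one, whose first step gives isomers.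
- Against: A1 has to be built over several steps on a preformed chromone, and its chromone enone absorbs in the same region as the diazoketone and can dimerise or isomerise. A2 is a labile ynol ether with a multi-step preparation of its own. The acetal and silyl groups of A3 would later be removed with the prenyl group already next to a free phenol.
- Comparison: the chosen route takes ring B ready-made from an inexpensive aldehyde, needs no photochemistry and is several steps shorter.

Alternative 2: The bond cut is C3'–C1'', between ring B and the prenyl group. The precursor is the isoflavone A4, whose 2'-oxygen carries a 1,1-dimethylallyl group.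
- Forward key step: on warming, if necessary with a mild lanthanide Lewis acid, a [3,3] shift through a chair transition state carries the allyl terminus to C3', the only free ortho position, and tautomerisation gives A5.
- For: the regiochemistry is fixed by geometry, since C1' is blocked. The prenyl group appears late, so the isoflavone core can be made by any standard method, oxidative ones included. On both points it is as strong as or stronger than the chosen plan.
- Against: the tertiary ether of A4 must be made on a hindered phenol that is the only free one, which calls for three sets of protecting groups and normally two steps (propargylic etherification, semihydrogenation). Tertiary allyl aryl ethers ionise easily and then give dealkylation or the reverse-prenyl isomer. The 2'-hydroxyl set free by the shift sits beside the new alkene and can cyclise to the chroman, both in the hot mixture and in the acidic removal of the three acetals of A5.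
- Comparison: the chosen strategy is shorter, introduces the prenyl group in one step, and never exposes it to acid with a free phenol beside it.

Alternative 3: This plan also disconnects at C3, but at the C3–C1' bond. Ring B is returned from C3 to C2, giving the trans-flavanonol mesylate A6, which descends from the same chalcone epoxide as the chosen route.
- Forward key step: A6 is ionised in a strongly ionising fluorinated alcohol with a hindered pyridine base. Ring B bridges to C3 as a phenonium ion, C2 becomes an oxocarbenium ion stabilised by O1, and loss of the C3 proton gives A7, which is identical with 15.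
- For: it follows the biosynthesis, the 2,4-dialkoxyphenyl group is an excellent neighbouring group, and it tolerates the alkenes as well as the chosen plan does. The chromone comes out directly at the right oxidation level without a separate ring closure.
- Against: the leaving group is on a carbon next to the C4 carbonyl, where ionisation is strongly retarded. Everything then depends on help from an aryl group that must stand antiperiplanar to the sulfonate, which means the diaxial conformer of the trans isomer. The C3 proton is acidic, and base can instead open ring C by β-elimination or lead to flavonol- and aurone-type products. From the epoxide three operations are needed (unmask and cyclise, sulfonylate, shift) where the chosen plan needs two.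
- Comparison: the chosen strategy forms its cation at the benzylic carbon, where the substrate stabilises it, and uses a reaction type with direct precedent on chalcone epoxides.

Key step: step 7

Remark on the chemistry: the target has no stereocentre, so 9 and 11 to 14 are carried as racemates or stereoisomer mixtures; 12 is expected to exist largely as its hydroxymethylene enol and is used crude. Allyl = prop-2-enyl, prenyl = 3-methylbut-2-enyl, MOM = methoxymethyl.

## Route

Step 1  
Reactants: 1 2,4-dihydroxybenzaldehyde; 2 prenyl bromide (1-bromo-3-methylbut-2-ene)  
Product: 3 2,4-dihydroxy-3-(3-methylbut-2-enyl)benzaldehyde  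
Conditions: KOH (10% aq.), 0 °C to rt  
Reagents that add atoms: prenyl bromide 2, CC(C)=CCBr  
Why: C-Alkylation of an ambident phenoxide: in water the oxygens are hydrogen-bonded, so the allylic bromide is taken up at carbon, preferentially at C3, which lies ortho to both oxygens and is favoured by the bond fixation of the chelated salicylaldehyde; the C5 and O-alkylated isomers that also form should be separable by chromatography.

Step 2  
Reactants: 3 2,4-dihydroxy-3-(3-methylbut-2-enyl)benzaldehyde; 4 allyl bromide (3-bromoprop-1-ene)  
Product: 5 2,4-bis(allyloxy)-3-(3-methylbut-2-enyl)benzaldehyde  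
Conditions: allyl bromide (2.5 equiv), K2CO3, DMF, 50 °C  
Reagents that add atoms: allyl bromide 4, C=CCBr  
Why: Williamson ether synthesis; DMF and gentle warming are needed for the chelated, flanked 2-hydroxyl, and the temperature stays far below that of an aromatic Claisen shift.

Step 3  
Reactants: 6 2',4',6'-trihydroxyacetophenone; 4 allyl bromide  
Product: 7 1-[2,4-bis(allyloxy)-6-hydroxyphenyl]ethanone  
Conditions: allyl bromide (2.1 equiv), K2CO3, acetone, reflux  
Reagents that add atoms: allyl bromide 4, C=CCBr  
Why: Williamson etherification under weak-base, aprotic conditions that favour O- over C-alkylation; the para and one ortho hydroxyl react, and the last ortho hydroxyl stays free because it is locked in a hydrogen bond to the carbonyl.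

Step 4  
Reactants: 7 1-[2,4-bis(allyloxy)-6-hydroxyphenyl]ethanone  
Product: 8 1-[2,4-bis(allyloxy)-6-(methoxymethoxy)phenyl]ethanone  
Conditions: NaH (1.1 equiv), DMF, 0 °C; then MOMCl, 0 °C to rt  
Reagents that add atoms: chloromethyl methyl ether, COCCl  
Why: Irreversible deprotonation breaks the hydrogen bond and the sodium phenoxide is alkylated by the reactive α-chloro ether; the acetal survives the base of steps 5 and 6 and is the only acid-labile oxygen substituent in the molecule.

Step 5  
Reactants: 8 1-[2,4-bis(allyloxy)-6-(methoxymethoxy)phenyl]ethanone; 5 2,4-bis(allyloxy)-3-(3-methylbut-2-enyl)benzaldehyde  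
Product: 10 (E)-1-[2,4-bis(allyloxy)-6-(methoxymethoxy)phenyl]-3-[2,4-bis(allyloxy)-3-(3-methylbut-2-enyl)phenyl]prop-2-en-1-one, via racemic aldol adduct 9 (not isolated)  
Conditions: KOH, EtOH, rt  
Reagents that add atoms: none  
Why: Claisen–Schmidt condensation: the methyl ketone enolate adds to the non-enolisable aldehyde and the β-hydroxy ketone 9 loses hydroxide by an E1cB path; the stereocentre of 9 disappears and the conjugated E-alkene is the thermodynamic product.

Step 6  
Reactants: 10 (E)-1-[2,4-bis(allyloxy)-6-(methoxymethoxy)phenyl]-3-[2,4-bis(allyloxy)-3-(3-methylbut-2-enyl)phenyl]prop-2-en-1-one  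
Product: 11 [2,4-bis(allyloxy)-6-(methoxymethoxy)phenyl]{(2R*,3S*)-3-[2,4-bis(allyloxy)-3-(3-methylbut-2-enyl)phenyl]oxiran-2-yl}methanone (trans, racemic)  
Conditions: H2O2 (30% aq.), NaOH (2 M aq.), MeOH–THF, 0 °C to rt  
Reagents that add atoms: hydrogen peroxide, OO  
Why: Weitz–Scheffer epoxidation: hydroperoxide anion adds to the enone β-carbon and the enolate displaces hydroxide from the O–O bond; rotation in the enolate lets the ring close to the less hindered trans-epoxide, so both new stereocentres are set in the (2R*,3S*) relative sense as a racemate, while the nucleophilic oxidant ignores the prenyl and allyl alkenes and the protected 2'-oxygen cannot cyclise.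

Step 7  
Reactants: 11 [2,4-bis(allyloxy)-6-(methoxymethoxy)phenyl]{(2R*,3S*)-3-[2,4-bis(allyloxy)-3-(3-methylbut-2-enyl)phenyl]oxiran-2-yl}methanone  
Product: 12 3-[2,4-bis(allyloxy)-6-(methoxymethoxy)phenyl]-2-[2,4-bis(allyloxy)-3-(3-methylbut-2-enyl)phenyl]-3-oxopropanal  
Conditions: BF3·OEt2 (1.2 equiv), CH2Cl2, −78 to −20 °C; then cold sat. aq. NaHCO3  
Reagents that add atoms: none  
Why: BF3 binds the oxirane oxygen and the C–O bond at the ring B benzylic carbon ionises, because the 2- and 4-allyloxy groups stabilise that cation while the other oxirane carbon is deactivated by the adjacent carbonyl. The aroyl group then moves with its bonding pair from the neighbouring carbon to the cationic centre, forming the C3–C4 bond, and the boron alkoxide left behind collapses to the aldehyde that becomes C2. The closest known reaction type is the Lewis-acid (Meinwald-type, semipinacol) rearrangement of chalcone epoxides to 2-formyl deoxybenzoins, a 1,2-acyl shift. No ring is closed. The one new stereocentre, the carbon bearing ring B, is enolisable, is not controlled and disappears in step 8. The step needs the acyl shift to win over hydride shift (which would give the 1,2-diketone) and over capture of the cation by fluoride or by the 2'-oxygen: the C–C(O) bond can align with the empty benzylic orbital once the trans-epoxide opens, the electron-rich trialkoxybenzoyl group migrates readily, and the 2'-oxygen is tied up as an acetal ether at low temperature. The prenyl group is meta to the cationic carbon and the O-allyl alkenes are poor nucleophiles, so no cation–alkene cyclisation is expected, and loss of the MOM group after the shift would only anticipate step 8.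

Step 8  
Reactants: 12 3-[2,4-bis(allyloxy)-6-(methoxymethoxy)phenyl]-2-[2,4-bis(allyloxy)-3-(3-methylbut-2-enyl)phenyl]-3-oxopropanal  
Product: 15 5,7-bis(allyloxy)-3-[2,4-bis(allyloxy)-3-(3-methylbut-2-enyl)phenyl]-4H-chromen-4-one, via free-phenol keto aldehyde 13 (not isolated), via 2-hydroxyisoflavanone hemiacetal 14 (not isolated)  
Conditions: conc. HCl (cat.), MeOH, 45 °C  
Reagents that add atoms: none  
Why: Acid-catalysed acetal exchange with methanol frees the 2'-phenol (13), which adds to the aldehyde in a 6-exo-trig closure to the hemiacetal 14; dehydration to the conjugated pyranone is the driving force. The prenyl alkene has only allyl ethers as neighbours at this stage, so no phenol is available for chroman formation.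

Step 9  
Reactants: 15 5,7-bis(allyloxy)-3-[2,4-bis(allyloxy)-3-(3-methylbut-2-enyl)phenyl]-4H-chromen-4-one  
Product: 16 licoisoflavone A, 3-[2,4-dihydroxy-3-(3-methylbut-2-enyl)phenyl]-5,7-dihydroxy-4H-chromen-4-one  
Conditions: Pd(PPh3)4 (5 mol %), morpholine (excess), THF, rt; dilute acid work-up  
Reagents that add atoms: none  
Why: Tsuji–Trost-type deallylation: Pd(PPh3)4, a zerovalent palladium complex, ionises each aryl allyl ether to a π-allyl complex and a phenoxide, and morpholine takes up the allyl group; the C-bound prenyl group has no leaving group and stays, and no acid is present while the phenols beside it are set free.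

## Compound list

```
1 | 2,4-dihydroxybenzaldehyde | O=Cc1ccc(O)cc1O | starting material
2 | prenyl bromide (1-bromo-3-methylbut-2-ene) | CC(C)=CCBr | starting material
3 | 2,4-dihydroxy-3-(3-methylbut-2-enyl)benzaldehyde | CC(C)=CCc1c(O)ccc(C=O)c1O | intermediate
4 | allyl bromide (3-bromoprop-1-ene) | C=CCBr | starting material
5 | 2,4-bis(allyloxy)-3-(3-methylbut-2-enyl)benzaldehyde | CC(C)=CCc1c(OCC=C)ccc(C=O)c1OCC=C | intermediate
6 | 2',4',6'-trihydroxyacetophenone | CC(=O)c1c(O)cc(O)cc1O | starting material
7 | 1-[2,4-bis(allyloxy)-6-hydroxyphenyl]ethanone | CC(=O)c1c(O)cc(OCC=C)cc1OCC=C | intermediate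
8 | 1-[2,4-bis(allyloxy)-6-(methoxymethoxy)phenyl]ethanone | CC(=O)c1c(OCOC)cc(OCC=C)cc1OCC=C | intermediate
9 | 1-[2,4-bis(allyloxy)-6-(methoxymethoxy)phenyl]-3-[2,4-bis(allyloxy)-3-(3-methylbut-2-enyl)phenyl]-3-hydroxypropan-1-one (racemic, drawn without configuration) | CC(C)=CCc1c(OCC=C)ccc(C(O)CC(=O)c2c(OCOC)cc(OCC=C)cc2OCC=C)c1OCC=C | intermediate (not isolated)
10 | (E)-1-[2,4-bis(allyloxy)-6-(methoxymethoxy)phenyl]-3-[2,4-bis(allyloxy)-3-(3-methylbut-2-enyl)phenyl]prop-2-en-1-one | CC(C)=CCc1c(OCC=C)ccc(/C=C/C(=O)c2c(OCOC)cc(OCC=C)cc2OCC=C)c1OCC=C | intermediate
11 | [2,4-bis(allyloxy)-6-(methoxymethoxy)phenyl]{(2R*,3S*)-3-[2,4-bis(allyloxy)-3-(3-methylbut-2-enyl)phenyl]oxiran-2-yl}methanone (trans, racemic, one enantiomer drawn) | O=C(c1c(OCOC)cc(OCC=C)cc1OCC=C)[C@@H]1O[C@H]1c1ccc(OCC=C)c(CC=C(C)C)c1OCC=C | intermediate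
12 | 3-[2,4-bis(allyloxy)-6-(methoxymethoxy)phenyl]-2-[2,4-bis(allyloxy)-3-(3-methylbut-2-enyl)phenyl]-3-oxopropanal (enolisable centre, drawn without configuration) | O=CC(C(=O)c1c(OCOC)cc(OCC=C)cc1OCC=C)c1ccc(OCC=C)c(CC=C(C)C)c1OCC=C | intermediate
13 | 3-[2,4-bis(allyloxy)-6-hydroxyphenyl]-2-[2,4-bis(allyloxy)-3-(3-methylbut-2-enyl)phenyl]-3-oxopropanal (drawn without configuration) | O=CC(C(=O)c1c(O)cc(OCC=C)cc1OCC=C)c1ccc(OCC=C)c(CC=C(C)C)c1OCC=C | intermediate (not isolated)
14 | 5,7-bis(allyloxy)-3-[2,4-bis(allyloxy)-3-(3-methylbut-2-enyl)phenyl]-2-hydroxychroman-4-one (diastereomer mixture, drawn without configuration) | OC1Oc2cc(OCC=C)cc(OCC=C)c2C(=O)C1c1ccc(OCC=C)c(CC=C(C)C)c1OCC=C | intermediate (not isolated)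
15 | 5,7-bis(allyloxy)-3-[2,4-bis(allyloxy)-3-(3-methylbut-2-enyl)phenyl]-4H-chromen-4-one | CC(C)=CCc1c(OCC=C)ccc(-c2coc3cc(OCC=C)cc(OCC=C)c3c2=O)c1OCC=C | intermediate
16 | licoisoflavone A, 3-[2,4-dihydroxy-3-(3-methylbut-2-enyl)phenyl]-5,7-dihydroxy-4H-chromen-4-one | CC(C)=CCc1c(O)ccc(-c2coc3cc(O)cc(O)c3c2=O)c1O | target
```

## Step count and least certain steps

Total step count: 9. Longest linear sequence: 7 steps (6 → 7 → 8 → 10 → 11 → 12 → 15 → 16; the ring B arm from 1 through 3 and 5 is equally long).

**Step 7 (key step).** The benzylic cation may be diverted from the acyl shift: hydride shift to the 1,2-diketone, capture by the 2'-oxygen after Lewis-acid loss of the acetal (flavanonol formation), or oligomerisation. The 2,4-dialkoxybenzyl cation is long-lived and the migrating aroyl group carries two ortho substituents, which makes these paths plausible. The fallback gives up the 1,2-shift and makes the C3–C1' bond by cross-coupling; it sets out from 7 and comes back at 16.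
- Heating 7 with N,N-dimethylformamide dimethyl acetal should give the enaminone (E)-1-[2,4-bis(allyloxy)-6-hydroxyphenyl]-3-(dimethylamino)prop-2-en-1-one F1, which I2 in CHCl3–pyridine should close to 5,7-bis(allyloxy)-3-iodo-4H-chromen-4-one F2.
- For ring B, commercial 1,3-bis(methoxymethoxy)benzene F3 is lithiated between its two acetal oxygens (n-BuLi, THF, 0 °C) and alkylated with 2 to give 1,3-bis(methoxymethoxy)-2-(3-methylbut-2-enyl)benzene F4. A second directed lithiation (n-BuLi, TMEDA) and quench with B(OMe)3 give [2,4-bis(methoxymethoxy)-3-(3-methylbut-2-enyl)phenyl]boronic acid F5.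
- Suzuki–Miyaura coupling of F2 with F5 (PdCl2(dppf), aq. Na2CO3, DME, 80 °C) should give 5,7-bis(allyloxy)-3-[2,4-bis(methoxymethoxy)-3-(3-methylbut-2-enyl)phenyl]-4H-chromen-4-one F6. Any allyl group lost here would be removed in the next operation anyway.
- Deallylation as in step 9 gives 5,7-dihydroxy-3-[2,4-bis(methoxymethoxy)-3-(3-methylbut-2-enyl)phenyl]-4H-chromen-4-one F7, and dilute HCl in MeOH at room temperature removes the two acetals to reach 16.
- The cost is that this last acid step meets the prenyl group with phenols being freed beside it, which is why it is only the reserve.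

**Step 1.** Poor regioselectivity and over-alkylation are likely, because C3, C5 and O4 of the dianion are all activated. The fallback sets out from 1 and returns at 3, with the regiochemistry fixed by a sigmatropic shift instead of an intermolecular alkylation.
- Alkylation of the non-chelated 4-hydroxyl with 4 (K2CO3, acetone) gives 4-(allyloxy)-2-hydroxybenzaldehyde F8.
- An aromatic Claisen rearrangement (N,N-diethylaniline, about 200 °C) delivers the allyl group to the position between the two oxygens, which the bond fixation of the chelated ring favours, giving 3-allyl-2,4-dihydroxybenzaldehyde F9.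
- Olefin cross-metathesis with 2-methylbut-2-ene (second-generation Grubbs catalyst, RuCl2(=CHPh)(PCy3)(H2IMes), CH2Cl2, 40 °C) turns the allyl into the prenyl group of 3.

**Step 6.** Conjugate addition of hydroperoxide may be slow, since the 2,4-dialkoxyphenyl group feeds electron density into the enone; retro-aldol cleavage in base and decomposition of the acid-labile epoxide during isolation may follow. The fallback builds the epoxide by a Darzens condensation and avoids the enone; it sets out from 8 and 5 and returns at 11.
- Enolisation of 8 (LiN(SiMe3)2, THF, −78 °C) and chlorination with TsCl gives 2-chloro-1-[2,4-bis(allyloxy)-6-(methoxymethoxy)phenyl]ethanone F10.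
- Condensation of F10 with 5 (KOt-Bu, THF, 0 °C) forms the Cα–Cβ bond and the oxirane in one operation, with the trans isomer expected to predominate.

**Step 9.** The π-allyl palladium intermediate may allylate C6 or C8 of the phenoxide of ring A, and the amine may attack C2 of the pyranone. The fallback replaces allyl transfer by isomerisation and hydrolysis; it sets out from 15 and returns at 16.
- H2-activated [Ir(cod)(PMePh2)2]PF6 in THF should isomerise the four allyl ethers to give 5,7-bis(prop-1-enyloxy)-3-[3-(3-methylbut-2-enyl)-2,4-bis(prop-1-enyloxy)phenyl]-4H-chromen-4-one F11. The trisubstituted prenyl alkene is not expected to move.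
- Dilute aqueous HCl in acetone at room temperature then hydrolyses the enol ethers far faster than it can protonate the prenyl alkene.

## Further compounds

```
F1 | step 7 | (E)-1-[2,4-bis(allyloxy)-6-hydroxyphenyl]-3-(dimethylamino)prop-2-en-1-one | CN(C)/C=C/C(=O)c1c(O)cc(OCC=C)cc1OCC=C
F2 | step 7 | 5,7-bis(allyloxy)-3-iodo-4H-chromen-4-one | O=c1c(I)coc2cc(OCC=C)cc(OCC=C)c12
F3 | step 7 | 1,3-bis(methoxymethoxy)benzene | COCOc1cccc(OCOC)c1
F4 | step 7 | 1,3-bis(methoxymethoxy)-2-(3-methylbut-2-enyl)benzene | COCOc1cccc(OCOC)c1CC=C(C)C
F5 | step 7 | [2,4-bis(methoxymethoxy)-3-(3-methylbut-2-enyl)phenyl]boronic acid | COCOc1ccc(B(O)O)c(OCOC)c1CC=C(C)C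
F6 | step 7 | 5,7-bis(allyloxy)-3-[2,4-bis(methoxymethoxy)-3-(3-methylbut-2-enyl)phenyl]-4H-chromen-4-one | CC(C)=CCc1c(OCOC)ccc(-c2coc3cc(OCC=C)cc(OCC=C)c3c2=O)c1OCOC
F7 | step 7 | 5,7-dihydroxy-3-[2,4-bis(methoxymethoxy)-3-(3-methylbut-2-enyl)phenyl]-4H-chromen-4-one | CC(C)=CCc1c(OCOC)ccc(-c2coc3cc(O)cc(O)c3c2=O)c1OCOC
F8 | step 1 | 4-(allyloxy)-2-hydroxybenzaldehyde | O=Cc1ccc(OCC=C)cc1O
F9 | step 1 | 3-allyl-2,4-dihydroxybenzaldehyde | C=CCc1c(O)ccc(C=O)c1O
F10 | step 6 | 2-chloro-1-[2,4-bis(allyloxy)-6-(methoxymethoxy)phenyl]ethanone | O=C(CCl)c1c(OCOC)cc(OCC=C)cc1OCC=C
F11 | step 9 | 5,7-bis(prop-1-enyloxy)-3-[3-(3-methylbut-2-enyl)-2,4-bis(prop-1-enyloxy)phenyl]-4H-chromen-4-one (E/Z mixture, drawn without alkene geometry) | CC=COc1cc(OC=CC)c2c(c1)occ(-c1ccc(OC=CC)c(CC=C(C)C)c1OC=CC)c2=O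
A1 | alternative 1 | (E)-1-diazo-4-[5,7-bis(methoxymethoxy)-4-oxo-4H-chromen-3-yl]but-3-en-2-one | [N-]=[N+]=CC(=O)/C=C/c1coc2cc(OCOC)cc(OCOC)c2c1=O
A2 | alternative 1 | triisopropyl[(5-methylhex-4-en-1-yn-1-yl)oxy]silane | CC(C)=CCC#CO[Si](C(C)C)(C(C)C)C(C)C
A3 | alternative 1 | 3-[2-hydroxy-3-(3-methylbut-2-enyl)-4-(triisopropylsilyloxy)phenyl]-5,7-bis(methoxymethoxy)-4H-chromen-4-one | CC(C)=CCc1c(O[Si](C(C)C)(C(C)C)C(C)C)ccc(-c2coc3cc(OCOC)cc(OCOC)c3c2=O)c1O
A4 | alternative 2 | 3-[4-(methoxymethoxy)-2-(2-methylbut-3-en-2-yloxy)phenyl]-5,7-bis(methoxymethoxy)-4H-chromen-4-one | C=CC(C)(C)Oc1cc(OCOC)ccc1-c1coc2cc(OCOC)cc(OCOC)c2c1=O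
A5 | alternative 2 | 3-[2-hydroxy-4-(methoxymethoxy)-3-(3-methylbut-2-enyl)phenyl]-5,7-bis(methoxymethoxy)-4H-chromen-4-one | CC(C)=CCc1c(OCOC)ccc(-c2coc3cc(OCOC)cc(OCOC)c3c2=O)c1O
A6 | alternative 3 | trans-5,7-bis(allyloxy)-2-[2,4-bis(allyloxy)-3-(3-methylbut-2-enyl)phenyl]-4-oxochroman-3-yl methanesulfonate (racemic, one enantiomer drawn) | O=C1c2c(OCC=C)cc(OCC=C)cc2O[C@H](c2ccc(OCC=C)c(CC=C(C)C)c2OCC=C)[C@H]1OS(C)(=O)=O
A7 | alternative 3 | 5,7-bis(allyloxy)-3-[2,4-bis(allyloxy)-3-(3-methylbut-2-enyl)phenyl]-4H-chromen-4-one | CC(C)=CCc1c(OCC=C)ccc(-c2coc3cc(OCC=C)cc(OCC=C)c3c2=O)c1OCC=C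
```
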